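Locants: flavanone unit O1, C2–C4, ring A = C4a–C8a, ring B = 1'–6'; flavone unit double-primed (ring A'' = C4a''–C8a''), its aryl ring triple-primed; the target is (2R,3S), 2,3-trans.
Endgame: hydrogen sulfate ⇐ hydrogenolysis of five benzyl ethers ⇐ sulfation of the single free phenol O7''-H, which the key step itself sets free.
Key disconnection C4–C4a: the protected biflavonoid is an isomer of a γ-lactone (benzofuran-2(3H)-one fused to ring A'' through O7'' and C8''). An O7''→C4a acyl migration (ring switch) closes flavanone ring C and opens the temporary lactone.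
Enabling feature: O7''–C7''–C8''–C3–C4 is a five-atom array that can be tied up as an aryl-ester lactone (activates C4, masks only O7'', makes C3 stereolabile). C4a of ring A lies between O1 and O5, para to O7, at six-ring distance from C4.
Lactone ⇐ hydroboration/oxidative lactonisation of a 1,1-disubstituted alkene ⇐ Suzuki union C3–C8'' of an 8''-iodoapigenin ether with an α-vinylboronate ⇐ Mitsunobu inversion (O1–C2) of a resolved propargylic alcohol. Ring order: flavone rings (bought with apigenin) → temporary lactone → flavanone ring C.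

Key step: step 12

Remark: the target is drawn as the free hydrogen sulfate, so the route ends with a cold stoichiometric acidification of the sodium salt; where C3 is a stereochemically irrelevant epimer mixture it is left undefined in the SMILES; 3,5-bis(benzyloxy)phenol is taken as a catalogue compound.

Step 1
Reactants: 1 apigenin
Product: 2 5-hydroxy-2-(4-hydroxyphenyl)-7-{[2-(trimethylsilyl)ethoxy]methoxy}-4H-chromen-4-one (7''-O-SEM-apigenin)
Conditions: SEMCl (1.05 equiv), K2CO3 (1.0 equiv), DMF, 0 °C to rt
Reagents that add atoms: 2-(trimethylsilyl)ethoxymethyl chloride, C[Si](C)(C)CCOCCl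
Why: Williamson-type O-alkylation in which one equivalent of weak base addresses only the most acidic phenol, O7''-H (vinylogous acid of the C4'' carbonyl), while O5''-H is chelated and O4'''-H is less acidic.

Step 2
Reactants: 2 7''-O-SEM-apigenin
Product: 3 5-(benzyloxy)-2-[4-(benzyloxy)phenyl]-7-{[2-(trimethylsilyl)ethoxy]methoxy}-4H-chromen-4-one
Conditions: BnBr (3 equiv), K2CO3 (4 equiv), Bu4NI (cat.), DMF, 60 °C
Reagents that add atoms: benzyl bromide, BrCc1ccccc1
Why: Exhaustive Williamson benzylation, in which warming, excess base and iodide catalysis also bring the chelated O5''-H to reaction and the SEM acetal is inert to base.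

Step 3
Reactants: 3 dibenzyl SEM ether of apigenin
Product: 4 5-(benzyloxy)-2-[4-(benzyloxy)phenyl]-8-iodo-7-{[2-(trimethylsilyl)ethoxy]methoxy}-4H-chromen-4-one
Conditions: NIS (1.1 equiv), TFA (cat.), MeCN/CH2Cl2, 0 °C to rt, dark
Reagents that add atoms: N-iodosuccinimide, O=C1CCC(=O)N1I
Why: Electrophilic aromatic iodination of the 5'',7''-dialkoxy ring A'', the most electron-rich arene present, at C8'' (between O7'' and the tied-back ring oxygen O1''), which is less hindered than C6'' (between two bulky alkoxy groups) and is the usual site in fully O-alkylated 5,7-dioxyflavones.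

Step 4
Reactants: 5 4-(benzyloxy)benzaldehyde
Product: 6 rac-1-[4-(benzyloxy)phenyl]prop-2-yn-1-ol
Conditions: HC≡CMgBr (1.3 equiv), THF, 0 °C; H2O
Reagents that add atoms: ethynylmagnesium bromide, C#C[Mg]Br
Why: 1,2-Addition of an alkynyl Grignard reagent to a non-enolisable aryl aldehyde.

Step 5
Reactants: 6 rac-1-[4-(benzyloxy)phenyl]prop-2-yn-1-ol
Product: 7 (S)-1-[4-(benzyloxy)phenyl]prop-2-yn-1-ol
Conditions: immobilised Candida antarctica lipase B, vinyl acetate (3 equiv), MTBE, 35 °C, stopped just past half conversion; chromatography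
Reagents that add atoms: none
Why: Lipase-catalysed kinetic resolution by enantioselective transesterification, in which the enzyme should acylate the (R)-alcohol (aryl as large, ethynyl as medium group) and leave the (S)-alcohol, the only stereocentre that has to be brought in from outside.

Step 6
Reactants: 7 (S)-1-[4-(benzyloxy)phenyl]prop-2-yn-1-ol; 8 3,5-bis(benzyloxy)phenol
Product: 9 (R)-1,3-bis(benzyloxy)-5-({1-[4-(benzyloxy)phenyl]prop-2-yn-1-yl}oxy)benzene
Conditions: PPh3, DIAD, toluene, −20 to 0 °C
Reagents that add atoms: none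
Why: Mitsunobu etherification (SN2 with inversion, S to R at C2) forms O1–C2; C3 is an sp carbon, so no β-hydrogen is available for elimination, the small, inductively withdrawing ethynyl group favours SN2 over ionisation, and the phenol reacts at oxygen.

Step 7
Reactants: 9 (R)-aryl propargyl ether
Product: 10 (R)-2-{3-[3,5-bis(benzyloxy)phenoxy]-3-[4-(benzyloxy)phenyl]prop-1-en-2-yl}-4,4,5,5-tetramethyl-1,3,2-dioxaborolane
Conditions: B2pin2 (1.1 equiv), (SIMes)CuCl (5 mol %), NaOtBu (5 mol %), MeOH (1.1 equiv), THF, −50 to −15 °C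
Reagents that add atoms: bis(pinacolato)diboron, CC1(C)OB(OC1(C)C)B1OC(C)(C)C(C)(C)O1
Why: Copper-catalysed formal hydroboration (borylcupration, then protonation by MeOH) of a terminal alkyne, in which an N-aryl NHC ligand and the propargylic oxygen direct boron to the internal carbon C3 and C2 is not touched.

Step 8
Reactants: 4 8''-iodoflavone; 10 α-vinylboronate
Product: 11 5-(benzyloxy)-2-[4-(benzyloxy)phenyl]-8-{(S)-3-[3,5-bis(benzyloxy)phenoxy]-3-[4-(benzyloxy)phenyl]prop-1-en-2-yl}-7-{[2-(trimethylsilyl)ethoxy]methoxy}-4H-chromen-4-one (S only through a change of CIP priorities; the spatial arrangement at C2 is unchanged)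
Conditions: Pd(OAc)2 (5 mol %), SPhos (10 mol %), K3PO4, THF/H2O, 45 °C
Reagents that add atoms: none
Why: Suzuki–Miyaura coupling forms the hindered C3–C8'' bond at the sp2 stage, where C3 has no acidic hydrogen and the β-aryloxy group cannot leave by E1cB, and a bulky biarylphosphine speeds up oxidative addition and reductive elimination at the di-ortho-substituted iodide.

Step 9
Reactants: 11 1,1-disubstituted alkene
Product: 13 5-(benzyloxy)-2-[4-(benzyloxy)phenyl]-8-{(1R)-1-[3,5-bis(benzyloxy)phenoxy]-1-[4-(benzyloxy)phenyl]-3-hydroxypropan-2-yl}-7-{[2-(trimethylsilyl)ethoxy]methoxy}-4H-chromen-4-one (C3 epimers), via pinacol boronate 12 (not isolated)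
Conditions: HBpin (2 equiv), [Ir(cod)Cl]2 (2.5 mol %), dppe (5 mol %), THF, rt; then NaBO3·4H2O, THF/H2O, rt
Reagents that add atoms: pinacolborane, CC1(C)OBOC1(C)C (boron in 12); sodium perborate, [Na+].[Na+].O[B-]1(O)OO[B-](O)(O)OO1 (oxygen on C4)
Why: Iridium-catalysed anti-Markovnikov hydroboration puts boron on the terminal carbon C4 without touching the pyrone carbonyl, perborate oxidation follows, and the new centre C3 forms as an epimer mixture that does not matter because C3 is equilibrated in step 12.

Step 10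
Reactants: 13 SEM-protected primary alcohol
Product: 14 5-(benzyloxy)-2-[4-(benzyloxy)phenyl]-8-{(1R)-1-[3,5-bis(benzyloxy)phenoxy]-1-[4-(benzyloxy)phenyl]-3-hydroxypropan-2-yl}-7-hydroxy-4H-chromen-4-one (C3 epimers)
Conditions: TBAF (4 equiv), THF, 50 °C; H2O
Reagents that add atoms: none
Why: Fluoride-induced fragmentation of the SEM acetal (attack at silicon, loss of ethene and formaldehyde) frees O7''-H under non-acidic conditions that leave the acid-sensitive C2–O1 benzylic ether and the benzyl ethers intact.

Step 11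
Reactants: 14 phenol–primary alcohol
Product: 16 5-(benzyloxy)-2-[4-(benzyloxy)phenyl]-9-{(R)-[3,5-bis(benzyloxy)phenoxy][4-(benzyloxy)phenyl]methyl}-4H-furo[2,3-h]chromene-4,8(9H)-dione (γ-lactone, C3 epimers), via lactol 15 (not isolated)
Conditions: TEMPO (0.2 equiv), PhI(OAc)2 (2.5 equiv), CH2Cl2, rt; aq. Na2S2O3 wash, short plug of neutral silica, used at once
Reagents that add atoms: none
Why: Oxoammonium (TEMPO) oxidation in which the aldehyde is trapped at once by the neighbouring O7''-H as a five-membered lactol that is oxidised on to the lactone (oxidative lactonisation of a 2-(2-hydroxyaryl)ethanol), so the elimination-prone free aldehyde does not build up and no base is present.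

Step 12
Reactants: 16 γ-lactone
Product: 19 (2R,3S)-5,7-bis(benzyloxy)-2-[4-(benzyloxy)phenyl]-3-{5-(benzyloxy)-2-[4-(benzyloxy)phenyl]-7-hydroxy-4-oxo-4H-chromen-8-yl}chroman-4-one, via silyl ether 17 (not isolated), via C3-epimeric ketone 18 (not isolated)
Conditions: TMSOTf (3 equiv), 2,6-di-tert-butyl-4-methylpyridine (3.5 equiv), CH2Cl2 (0.01 M), −78 to −20 °C; aq. NaHCO3; then PPTS (10 mol %), CH2Cl2, rt
Reagents that add atoms: none
Why: Proposed new method: silylation of the pyrone carbonyl oxygen on C4'' turns ring A'' into a 4-silyloxybenzopyrylium and so makes O7'' an excellent leaving group, a second TMSOTf activates the strained aryl-ester carbonyl C4, C4a of the 3,5-dibenzyloxyphenoxy ring attacks it, and the cis-fused tetrahedral intermediate collapses with cleavage of C4–O7'' while the hindered pyridine takes up the arenium proton, so that the lactone is isomerised to the aryl ketone, whose O7''-silyl ether is hydrolysed on work-up. The closest known reaction types are the Lewis-acid Fries rearrangement (acyl transfer from an aryl ester to an arene carbon), the intramolecular Friedel–Crafts acylation of 3-aryloxypropanoic acid derivatives to chroman-4-ones and the BF3-mediated acylation of phloroglucinol ethers with arylacetic acids; what is new is a benzofuran-2(3H)-one as internal acyl donor under buffered silyl triflate activation. The one ring that closes (flavanone ring C) forms by a 6-exo-trig attack of an arene carbon on the carbonyl group (SEAr at C4a), while the temporary five-membered lactone opens. C2 is not involved and stays R, whereas C3 is stereolabile both in 16 (acidic lactone C–H) and in the product (benzylic α-keto C–H), so the epimers should funnel through the less hindered transition state and the PPTS equilibration should settle on the 2,3-trans (3S) isomer with both aryl groups equatorial, under control of C2. Regioselectivity is structural, because the two positions ortho to O1 are equivalent, each lies between two oxygens and para to the third, and the position between O5 and O7 cannot reach C4. Chemoselectivity against ionisation of the p-benzyloxybenzylic C2–O1 bond, β-elimination of the aryloxide and dehydration of the tetrahedral intermediate to a benzofuran rests on the absence of free Brønsted acid and of an effective base, the low temperature, the acyl group on C3 that destabilises a C2 cation, and the silyl cap that keeps the released O7'' from adding back to C4.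

Step 13
Reactants: 19 pentabenzyl biflavonoid with free O7''-H
Product: 20 sodium (2R,3S)-pentabenzyl biflavonoid 7''-O-sulfate
Conditions: SO3·pyridine (5 equiv), pyridine, rt; aq. NaHCO3; Sephadex LH-20
Reagents that add atoms: sulfur trioxide pyridine complex, O=S(=O)([O-])[n+]1ccccc1; sodium hydrogen carbonate, [Na+].OC([O-])=O
Why: O-Sulfation of a phenol with a sulfur trioxide–amine complex, in which O7''-H is the only free hydroxyl group so that site selectivity is structural, and the weakly basic medium should leave C2 intact and C3 trans.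

Step 14
Reactants: 20 sodium pentabenzyl 7''-O-sulfate
Product: 22 target, (2R,3S)-naringenin-(3→8'')-apigenin 7''-O-(hydrogen sulfate), via sodium salt 21 (not isolated)
Conditions: H2 (1 atm), 10% Pd/C, THF/MeOH, rt; filtration; HCl (1.0 equiv, 0.1 M), 0 °C, immediate desalting on C18, lyophilisation
Reagents that add atoms: none
Why: Catalytic hydrogenolysis of five aryl benzyl ethers, to which aryl sulfate salts, the pyrone C2''=C3'' bond and the flavanone should be inert under mild conditions, followed by a brief cold stoichiometric acidification that converts the salt into the hydrogen sulfate without touching a stereocentre.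

Compound list
1 | apigenin | O=c1cc(-c2ccc(O)cc2)oc2cc(O)cc(O)c12 | starting material
2 | 7''-O-SEM-apigenin | O=c1cc(-c2ccc(O)cc2)oc2cc(OCOCC[Si](C)(C)C)cc(O)c12 | intermediate
3 | 5'',4'''-di-O-benzyl-7''-O-SEM-apigenin | O=c1cc(-c2ccc(OCc3ccccc3)cc2)oc2cc(OCOCC[Si](C)(C)C)cc(OCc3ccccc3)c12 | intermediate
4 | 8''-iodo-5'',4'''-di-O-benzyl-7''-O-SEM-apigenin | O=c1cc(-c2ccc(OCc3ccccc3)cc2)oc2c(I)c(OCOCC[Si](C)(C)C)cc(OCc3ccccc3)c12 | intermediate
5 | 4-(benzyloxy)benzaldehyde | O=Cc1ccc(OCc2ccccc2)cc1 | starting material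
6 | rac-1-[4-(benzyloxy)phenyl]prop-2-yn-1-ol | C#CC(O)c1ccc(OCc2ccccc2)cc1 | intermediate
7 | (S)-1-[4-(benzyloxy)phenyl]prop-2-yn-1-ol | C#C[C@H](O)c1ccc(OCc2ccccc2)cc1 | intermediate
8 | 3,5-bis(benzyloxy)phenol | Oc1cc(OCc2ccccc2)cc(OCc2ccccc2)c1 | starting material
9 | (R)-aryl propargyl ether | C#C[C@@H](Oc1cc(OCc2ccccc2)cc(OCc2ccccc2)c1)c1ccc(OCc2ccccc2)cc1 | intermediate
10 | (R)-α-vinylboronate | C=C(B1OC(C)(C)C(C)(C)O1)[C@@H](Oc1cc(OCc2ccccc2)cc(OCc2ccccc2)c1)c1ccc(OCc2ccccc2)cc1 | intermediate
11 | 1,1-disubstituted alkene (C3=C4H2, C3–C8'' formed, 7''-O-SEM) | C=C([C@@H](Oc1cc(OCc2ccccc2)cc(OCc2ccccc2)c1)c1ccc(OCc2ccccc2)cc1)c1c(OCOCC[Si](C)(C)C)cc(OCc2ccccc2)c2c(=O)cc(-c3ccc(OCc4ccccc4)cc3)oc12 | intermediate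
12 | primary pinacol boronate at C4 (C3 epimers, not isolated) | CC1(C)OB(CC([C@@H](Oc2cc(OCc3ccccc3)cc(OCc3ccccc3)c2)c2ccc(OCc3ccccc3)cc2)c2c(OCOCC[Si](C)(C)C)cc(OCc3ccccc3)c3c(=O)cc(-c4ccc(OCc5ccccc5)cc4)oc23)OC1(C)C | intermediate
13 | primary alcohol at C4, 7''-O-SEM (C3 epimers) | OCC([C@@H](Oc1cc(OCc2ccccc2)cc(OCc2ccccc2)c1)c1ccc(OCc2ccccc2)cc1)c1c(OCOCC[Si](C)(C)C)cc(OCc2ccccc2)c2c(=O)cc(-c3ccc(OCc4ccccc4)cc3)oc12 | intermediate
14 | primary alcohol at C4, free O7''-H (C3 epimers) | OCC([C@@H](Oc1cc(OCc2ccccc2)cc(OCc2ccccc2)c1)c1ccc(OCc2ccccc2)cc1)c1c(O)cc(OCc2ccccc2)c2c(=O)cc(-c3ccc(OCc4ccccc4)cc3)oc12 | intermediate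
15 | lactol O7''–C4H(OH) (not isolated) | OC1Oc2cc(OCc3ccccc3)c3c(=O)cc(-c4ccc(OCc5ccccc5)cc4)oc3c2C1[C@@H](Oc1cc(OCc2ccccc2)cc(OCc2ccccc2)c1)c1ccc(OCc2ccccc2)cc1 | intermediate
16 | γ-lactone O7''–C4(=O) (furo[2,3-h]chromene-4,8-dione, C3 epimers) | O=C1Oc2cc(OCc3ccccc3)c3c(=O)cc(-c4ccc(OCc5ccccc5)cc4)oc3c2C1[C@@H](Oc1cc(OCc2ccccc2)cc(OCc2ccccc2)c1)c1ccc(OCc2ccccc2)cc1 | intermediate
17 | ring-switched ketone as O7''-trimethylsilyl ether (C3 epimers, not isolated) | O=C1c2c(OCc3ccccc3)cc(OCc3ccccc3)cc2O[C@@H](c2ccc(OCc3ccccc3)cc2)C1c1c(O[Si](C)(C)C)cc(OCc2ccccc2)c2c(=O)cc(-c3ccc(OCc4ccccc4)cc3)oc12 | intermediate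
18 | ring-switched ketone, free O7''-H (C3 epimers, not isolated) | O=C1c2c(OCc3ccccc3)cc(OCc3ccccc3)cc2O[C@@H](c2ccc(OCc3ccccc3)cc2)C1c1c(O)cc(OCc2ccccc2)c2c(=O)cc(-c3ccc(OCc4ccccc4)cc3)oc12 | intermediate
19 | (2R,3S)-pentabenzyl biflavonoid, free O7''-H | O=C1c2c(OCc3ccccc3)cc(OCc3ccccc3)cc2O[C@@H](c2ccc(OCc3ccccc3)cc2)[C@@H]1c1c(O)cc(OCc2ccccc2)c2c(=O)cc(-c3ccc(OCc4ccccc4)cc3)oc12 | intermediate
20 | sodium (2R,3S)-pentabenzyl biflavonoid 7''-O-sulfate | [Na+].O=C1c2c(OCc3ccccc3)cc(OCc3ccccc3)cc2O[C@@H](c2ccc(OCc3ccccc3)cc2)[C@@H]1c1c(OS(=O)(=O)[O-])cc(OCc2ccccc2)c2c(=O)cc(-c3ccc(OCc4ccccc4)cc3)oc12 | intermediate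
21 | sodium salt of the target (not isolated) | [Na+].O=C1c2c(O)cc(O)cc2O[C@@H](c2ccc(O)cc2)[C@@H]1c1c(OS(=O)(=O)[O-])cc(O)c2c(=O)cc(-c3ccc(O)cc3)oc12 | intermediate
22 | (2R,3S)-naringenin-(3→8'')-apigenin 7''-O-(hydrogen sulfate) | O=C1c2c(O)cc(O)cc2O[C@@H](c2ccc(O)cc2)[C@@H]1c1c(OS(=O)(=O)O)cc(O)c2c(=O)cc(-c3ccc(O)cc3)oc12 | target

Total step count: 14. Longest linear sequence: 11 steps (5 to 22, steps 4–14).

Steps most likely to fail

**Step 12 (proposed new method).** The C2–O1 benzylic ether may ionise. The aryloxide may be lost by β-elimination from the enolisable lactone before the acyl transfer sets in. The tetrahedral intermediate may dehydrate to a benzofuran instead of collapsing to the ketone.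

The fallback is the classical intramolecular Friedel–Crafts acylation with O7'' kept protected. It sets out from 13.
- TEMPO/PhI(OAc)2 in MeCN/H2O should give the carboxylic acid F1.
- 1-Chloro-N,N,2-trimethylpropenylamine in CH2Cl2 should convert it under neutral conditions into the acid chloride F2.
- AgOTf with 2,6-di-tert-butyl-4-methylpyridine at −78 °C should close C4–C4a to the 7''-O-SEM flavanone F3, which is equilibrated to 2,3-trans with PPTS.
- TBAF buffered with AcOH removes the SEM group, and the sequence comes back to the route at 19.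

**Step 8.** Transmetalation and reductive elimination at the di-ortho-substituted iodide may be slow. Protodeboronation, β-aryloxide elimination from the alkenylpalladium species, or ionisation of the allylic aryl ether by Pd(0) (loss of the C2 configuration) could then take over.

The fallback is a palladium-free, copper-mediated Stille-type coupling. It sets out from 9.
- Molybdenum-catalysed α-selective hydrostannation (Bu3SnH, Mo(CO)3(CNtBu)3, THF) should give the α-tributylstannyl alkene F4.
- F4 is coupled with 4 by copper(I) thiophene-2-carboxylate in NMP at rt, and the sequence comes back to the route at 11.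

**Step 6.** The activated oxyphosphonium ion is p-benzyloxybenzylic and propargylic and may partly ionise, which would erode the enantiomeric purity at C2.

The fallback is catalyst-controlled and enantioconvergent, a copper-catalysed propargylic etherification through a copper allenylidene. It sets out from 6 without resolution.
- Ac2O/pyridine should give the racemic propargylic acetate F5.
- F5 is treated with 8, CuOTf, the chiral pybox enantiomer that delivers the (R)-ether, and iPr2NEt at −20 °C, and the sequence comes back to the route at 9.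

Further compounds
F1 | step 12 | (3R)-3-[3,5-bis(benzyloxy)phenoxy]-3-[4-(benzyloxy)phenyl]-2-(5''-benzyloxy-4'''-benzyloxy-7''-O-SEM-flavon-8''-yl)propanoic acid (C3 epimers) | OC(=O)C([C@@H](Oc1cc(OCc2ccccc2)cc(OCc2ccccc2)c1)c1ccc(OCc2ccccc2)cc1)c1c(OCOCC[Si](C)(C)C)cc(OCc2ccccc2)c2c(=O)cc(-c3ccc(OCc4ccccc4)cc3)oc12
F2 | step 12 | acid chloride of F1 (C3 epimers) | ClC(=O)C([C@@H](Oc1cc(OCc2ccccc2)cc(OCc2ccccc2)c1)c1ccc(OCc2ccccc2)cc1)c1c(OCOCC[Si](C)(C)C)cc(OCc2ccccc2)c2c(=O)cc(-c3ccc(OCc4ccccc4)cc3)oc12
F3 | step 12 | (2R,3S)-pentabenzyl biflavonoid 7''-O-SEM ether | O=C1c2c(OCc3ccccc3)cc(OCc3ccccc3)cc2O[C@@H](c2ccc(OCc3ccccc3)cc2)[C@@H]1c1c(OCOCC[Si](C)(C)C)cc(OCc2ccccc2)c2c(=O)cc(-c3ccc(OCc4ccccc4)cc3)oc12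
F4 | step 8 | (S)-{3-[3,5-bis(benzyloxy)phenoxy]-3-[4-(benzyloxy)phenyl]prop-1-en-2-yl}tributylstannane (same spatial arrangement at C2 as in 9) | C=C([Sn](CCCC)(CCCC)CCCC)[C@@H](Oc1cc(OCc2ccccc2)cc(OCc2ccccc2)c1)c1ccc(OCc2ccccc2)cc1
F5 | step 6 | rac-1-[4-(benzyloxy)phenyl]prop-2-yn-1-yl acetate | C#CC(OC(C)=O)c1ccc(OCc2ccccc2)cc1
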